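Remark on the chemistry (assumption): the facial sense of the zinc–ProPhenol alkynylation in step 3 is assumed to follow that of the same catalyst in aldol additions; the configuration of 8 would be checked by Mosher ester analysis and the antipodal ligand used if needed.

## Analysis of the target

Target 32 is a germacranolide of the heliangolide type: a ten-membered carbocycle (C1–C10) trans-fused across C6–C7 to an α-methylene-γ-butyrolactone (lactone oxygen on C6, C11 on C7, carbonyl C12, exocyclic methylene C13). The ring carries a Z trisubstituted olefin C4=C5 (methyl C15), a 1,10-epoxide derived from an E olefin (methyl C14 on C10), a free allylic hydroxyl at C3 and, at C8, the ester of (2S,3S)-2,3-dimethyloxirane-2-carboxylic acid. The six ring stereocentres are 1R,3S,6R,7R,8R,10R. The C6 oxygen lies on the face opposite to the C7–C11 bond, the C8 oxygen on the same face as C7–C11, and C3 is insulated from this triad by the C4=C5 olefin. Sensitive groups are the methylene lactone (Michael acceptor), the glycidic ester, and the 1,10-epoxide, which cyclises transannularly onto C4=C5 under acid. The difficulties are the closure of a ten-membered ring that holds one E and one Z trisubstituted olefin, the contiguous C6–C7–C8 triad on a mobile ring, and telling four olefins apart late in the route. The strategy rests on the fact that C6, C7 and C8 carry O, C and O in sequence. A C7–C8 epoxide syn to the C6 oxygen, opened at C7 by a two-carbon carbanion anchored on O6, creates the C7–C11 bond, the lactone ring and the O–C–O triad in one step.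

## Retrosynthetic reasoning

32 ⇒ 31. The C3 hydroxyl is unmasked last. A free allylic hydroxyl at C3 would steer a peracid to C4=C5, so it stays silylated until the 1,10-epoxide is in place.

31 ⇒ 30. The C1–O and C10–O bonds are cut back to the E olefin C1=C10 of 30. It is the only electron-rich, unfunctionalised olefin left at that stage, so an electrophilic oxidant should find it without a directing group.

30 ⇒ 25 + 29. The C8–O ester bond is cut with inversion in mind. A cis C7–C8 epoxide syn to O6 necessarily leaves the C8 oxygen on the face of O6, opposite to what 32 needs, so alcohol 25 is the 8S epimer and the esterification must invert it. Acid 29 is traced to 26 through allylic alcohol 27 and epoxy alcohol 28, which sets both oxirane centres by reagent control before the coupling.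

25 ⇒ 23 (key disconnection). The C7–C11 bond and the C11=C13 bond are cut. This leaves the phosphonoacetate 23 of a syn epoxy alcohol, in which the carbanion on O6 can reach only C7 in a five-membered closure. One operation then gives the lactone, the C7 configuration by inversion, the C8 oxygen and the methylene group.

23 ⇒ 21 + 22, and 21 ⇒ 20. The ester C–O bond is cut to epoxy alcohol 21 and acid 22. The epoxide is traced to the cis C7=C8 olefin of trienol 20, with the C6 hydroxyl directing the oxidant to its own face.

20 ⇒ 19 ⇒ 18. The ring is opened at C7=C8, the only disubstituted ring olefin, which leads to an acyclic tetraene with two terminal vinyl groups. O6 is silylated in 18 and 19 so that the metathesis catalyst does not settle on C7.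

18 ⇒ 17 ⇒ 16 ⇒ 12 + 13. The C6 carbinol is traced to dienone 16, whose two flanks (vinyl, and a Z alkenyl group with a cis substituent) differ enough for catalyst-controlled reduction. The C5–C6 bond is cut to the Z alkenyl iodide 12 and the acrylic Weinreb amide 13.

12 ⇒ 11 ⇒ 9. The Z iodoalkene and its methyl group C15 are traced to the terminal propargylic alcohol 9. Addition of methyl and a metal across the alkyne, directed by the C3 alkoxide, fixes the Z geometry.

9 ⇒ 8 ⇒ 6 + 7. The C3–C4 bond is cut to aldehyde 6 and alkyne 7. An enantioselective alkynylation sets C3, the stereocentre from which the absolute configuration of the ring is later built.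

6 ⇒ 5 ⇒ 1 + 2. The C1–C2 bond is cut to an alkenylmetal from enyne 1 and to 2. Syn methylmetalation of the alkyne sets the E geometry of C1=C10 and brings in C14.

## Alternatives that were turned down

Alternative 1: The C1=C10 olefin and a C3 carbonyl are traced back to a C3–C10 bond, that is, to a cyclobutanol fused to an eight-membered ring with a sulfonate on C1. In the forward sense a fluoride source frees the tertiary C3 alkoxide, which expels the C1 leaving group while C3–C10 breaks (Grob fragmentation). The two small rings merge into the ten-membered enone lactone A1.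
- For: the medium ring is made by fragmentation, with no entropic penalty and no dilution. The E geometry follows stereospecifically from the antiperiplanar arrangement. On ring formation this is stronger than a metathesis closure.
- Against: three stereocentres (C1, C3, C10) and a regio- and stereodefined cyclobutane must be built only to be destroyed.
- Against: A1 holds a C3 ketone conjugated with C4=C5 and has the lactone oxygen at the γ position, so base can expel the carboxylate. The ketone must still be reduced to the 3S alcohol on the ring by substrate control.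
- Against: A1 lacks C13 and the C8 ester, so methylenation, deprotection and esterification follow.
- In its place the chosen strategy sets C3 early by catalyst control and delivers lactone, methylene group and triad together.

Alternative 2: The ring is traced to a six-membered ring from the chiral pool. The potassium alkoxide of a 1,2-dialkenylcyclohexenol undergoes an anionic oxy-Cope shift that forms C8–C9 and cleaves the former ring bond, giving the cyclodecadienone A2 with the ketone at C6, silicon at C8 and a silyl ether at C3.
- For: this ring expansion is well precedented for the germacrane skeleton, needs no dilution, and draws its olefin geometries from the chair transition state and the starting ring. On ring formation it is stronger than the chosen route.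
- Against: A2 contains none of C11–C13 and C7 is a bare methylene. After the key step the route still needs an alkylation at C7 trans to the future C6 oxygen, a face-selective reduction of the C6 ketone, lactonisation, methylenation, and oxidative conversion of the C8 silicon into oxygen in the presence of two trisubstituted olefins.
- Against: the C6–C7–C8 triad would be built one centre at a time under substrate control on a flexible ring.
- The chosen strategy spends more risk on closing the ring but obtains the triad from one stereospecific opening.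

Alternative 3: The ring is cut at C5–C6. A Z alkenyl iodide at C5 adds to a C6 aldehyde in a chromium-mediated, nickel-catalysed reaction (Nozaki–Hiyama–Kishi), and the C6 alkoxide closes the lactone on a C12 ester to give A3.
- For: the closure is proven for medium rings and tolerates the Z iodide. C7 and C8 are set in the open chain by reliable methods, and the lactone forms by itself. On ring closure this is as strong as or stronger than metathesis.
- Against: C6 is created in the cyclisation, so its configuration rests on macrocyclic diastereocontrol.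
- Against: the aldehyde has an epimerisable α centre and a β oxygen.
- Against: A3 still needs α-methylenation of the lactone and removal of the 4-methoxybenzyl ether by an oxidant, next to an electron-rich diene.
- In its place the chosen strategy sets C6 by a catalyst before the ring exists and forms the methylene lactone directly. The same type of ring closure is kept as a fallback below.

Key step: step 14

## Route

Step 1
Reactants: 1 pent-1-en-4-yne; 2 oxirane
Product: 5 (3E)-4-methylhepta-3,6-dien-1-ol, via alkenylalane 3 (not isolated), via lithium alkenylalanate 4 (not isolated)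
Conditions: Me3Al (2 equiv), Cp2ZrCl2 (25 mol %), CH2Cl2, 0 °C → rt; volatiles removed; n-BuLi, hexane, 0 °C; then 2, THF, −30 °C → rt
Reagents that add atoms: trimethylaluminium, C[Al](C)C
Why: Zirconium-catalysed syn methylalumination of the terminal alkyne (Negishi carboalumination) puts the methyl group C14 on the internal carbon and aluminium on C1, which fixes the E geometry of C1=C10; the isolated vinyl group does not react. The alanate made with n-BuLi transfers the alkenyl group to oxirane with retention and forms C1–C2.

Step 2
Reactants: 5 (3E)-4-methylhepta-3,6-dien-1-ol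
Product: 6 (3E)-4-methylhepta-3,6-dienal
Conditions: Dess–Martin periodinane, pyridine, CH2Cl2, 0 °C; used without chromatography
Reagents that add atoms: none
Why: Hypervalent-iodine oxidation under buffered, non-enolising conditions should keep the β,γ-unsaturated aldehyde from moving into conjugation; the aldehyde is used at once.

Step 3
Reactants: 6 (3E)-4-methylhepta-3,6-dienal; 7 ethynyltrimethylsilane
Product: 8 (3S,5E)-6-methyl-1-(trimethylsilyl)nona-5,8-dien-1-yn-3-ol
Conditions: Me2Zn (3 equiv), (R,R)-ProPhenol (10 mol %), Ph3P=O (20 mol %), toluene, 0–4 °C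
Reagents that add atoms: none
Why: Enantioselective alkynylation of an aldehyde by a zinc alkynylide on the dinuclear zinc–ProPhenol catalyst (Trost alkynylation); addition to the Re face gives the 3S carbinol (C3 of the target). The conditions are cold and free of amine base, so the aldehyde should neither enolise nor conjugate.

Step 4
Reactants: 8 (3S,5E)-6-methyl-1-(trimethylsilyl)nona-5,8-dien-1-yn-3-ol
Product: 9 (3S,5E)-6-methylnona-5,8-dien-1-yn-3-ol
Conditions: K2CO3, MeOH, rt
Reagents that add atoms: none
Why: Methanolysis of the alkynyl C–Si bond; the carbinol centre is not touched.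

Step 5
Reactants: 9 (3S,5E)-6-methylnona-5,8-dien-1-yn-3-ol
Product: 11 (1Z,3S,5E)-1-iodo-2,6-dimethylnona-1,5,8-trien-3-ol, via alkenylmagnesium alkoxide 10 (not isolated)
Conditions: MeMgBr (3.5 equiv), CuI (15 mol %), THF, −20 °C → rt; then I2, THF, −40 → 0 °C
Reagents that add atoms: methylmagnesium bromide, C[Mg]Br; iodine, II
Why: Copper-catalysed anti carbomagnesiation of the propargylic alkoxide (Duboudin–Jousseaume reaction): the methyl group C15 adds to the carbon next to the carbinol and magnesium ends on the terminal carbon, held cis to C3 in a five-membered chelate. Iodinolysis with retention gives the Z iodide, the geometry of C4=C5.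

Step 6
Reactants: 11 (1Z,3S,5E)-1-iodo-2,6-dimethylnona-1,5,8-trien-3-ol
Product: 12 tert-butyl{[(1Z,3S,5E)-1-iodo-2,6-dimethylnona-1,5,8-trien-3-yl]oxy}dimethylsilane
Conditions: TBSCl, imidazole, DMF, rt
Reagents that add atoms: tert-butyldimethylsilyl chloride, CC(C)(C)[Si](C)(C)Cl
Why: Standard silylation of a secondary alcohol; the silyl ether masks O3 until the last step and later shields C4=C5.

Step 7
Reactants: 12 tert-butyl{[(1Z,3S,5E)-1-iodo-2,6-dimethylnona-1,5,8-trien-3-yl]oxy}dimethylsilane; 13 N-methoxy-N-methylprop-2-enamide
Product: 16 (4Z,6S,8E)-6-[(tert-butyldimethylsilyl)oxy]-5,9-dimethyldodeca-1,4,8,11-tetraen-3-one, via alkenyllithium 14 (not isolated), via lithium hemiaminal 15 (not isolated)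
Conditions: t-BuLi (2.1 equiv), Et2O, −78 °C; then 13, −78 °C; inverse quench into cold aqueous buffer (pH 5)
Reagents that add atoms: none
Why: Iodine–lithium exchange goes with retention of the Z geometry (kept at −78 °C to avoid silyl migration from oxygen to carbon). Acylation by the Weinreb amide stops at the chelated adduct 15, which releases the vinyl ketone only on quench, so C5–C6 forms without over-addition.

Step 8
Reactants: 16 (4Z,6S,8E)-6-[(tert-butyldimethylsilyl)oxy]-5,9-dimethyldodeca-1,4,8,11-tetraen-3-one
Product: 17 (3S,4Z,6S,8E)-6-[(tert-butyldimethylsilyl)oxy]-5,9-dimethyldodeca-1,4,8,11-tetraen-3-ol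
Conditions: (R)-2-methyl-CBS-oxazaborolidine (0.5 equiv), catecholborane, toluene, −78 °C
Reagents that add atoms: none
Why: Corey–Bakshi–Shibata reduction: the ketone binds the catalyst anti to its larger flank, the Z trisubstituted alkenyl group whose cis substituent sits next to the carbonyl, and the (R)-catalyst should then give the 3S carbinol (C6 of the target). Catecholborane at −78 °C reduces 1,2 and leaves the olefins alone.

Step 9
Reactants: 17 (3S,4Z,6S,8E)-6-[(tert-butyldimethylsilyl)oxy]-5,9-dimethyldodeca-1,4,8,11-tetraen-3-ol
Product: 18 (3S,4Z,6S,8E)-6-[(tert-butyldimethylsilyl)oxy]-5,9-dimethyl-3-[(triethylsilyl)oxy]dodeca-1,4,8,11-tetraene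
Conditions: TESCl, imidazole, CH2Cl2, 0 °C
Reagents that add atoms: chlorotriethylsilane, CC[Si](Cl)(CC)CC
Why: Silylation of the secondary alcohol; the triethylsilyl group is needed only for step 10 and comes off selectively in step 11.

Step 10
Reactants: 18 (3S,4Z,6S,8E)-6-[(tert-butyldimethylsilyl)oxy]-5,9-dimethyl-3-[(triethylsilyl)oxy]dodeca-1,4,8,11-tetraene
Product: 19 (3S,6S)-3-[(tert-butyldimethylsilyl)oxy]-4,10-dimethyl-6-[(triethylsilyl)oxy]cyclodeca-1(10)E,4Z,7Z-triene (target numbering)
Conditions: second-generation Grubbs catalyst RuCl2(=CHPh)(PCy3)(H2IMes) (10 mol %), toluene (1 mM), 70 °C, argon purge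
Reagents that add atoms: none
Why: Ring-closing metathesis between the two monosubstituted olefins, the least hindered positions; the catalyst loads on the allyl terminus (C8), and the silyloxy group at C6 keeps it off C7, from where a carbene could close a seven-membered ring onto C1=C10. The Z C4=C5 bond folds the chain, and the new olefin is expected cis, the less strained geometry in a ten-membered ring that already holds an E olefin.

Step 11
Reactants: 19 (3S,6S)-3-[(tert-butyldimethylsilyl)oxy]-4,10-dimethyl-6-[(triethylsilyl)oxy]cyclodeca-1(10)E,4Z,7Z-triene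
Product: 20 (3S,6S)-3-[(tert-butyldimethylsilyl)oxy]-4,10-dimethylcyclodeca-1(10)E,4Z,7Z-trien-6-ol (target numbering)
Conditions: HF·pyridine, pyridine, THF, 0 °C
Reagents that add atoms: none
Why: Buffered HF·pyridine cleaves a triethylsilyl ether much faster than a tert-butyldimethylsilyl ether, so only O6 is freed as the directing group for step 12.

Step 12
Reactants: 20 (3S,6S)-3-[(tert-butyldimethylsilyl)oxy]-4,10-dimethylcyclodeca-1(10)E,4Z,7Z-trien-6-ol
Product: 21 (3S,6R,7R,8S)-3-[(tert-butyldimethylsilyl)oxy]-7,8-epoxy-4,10-dimethylcyclodeca-1(10)E,4Z-dien-6-ol (target numbering)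
Conditions: VO(acac)2 (5 mol %), t-BuOOH (1.3 equiv, in decane), CH2Cl2, 0 °C
Reagents that add atoms: tert-butyl hydroperoxide, CC(C)(C)OO
Why: Hydroxyl-directed epoxidation by the vanadium peroxo complex bound to O6; on medium-ring cis allylic alcohols oxygen is delivered to the face of the hydroxyl, which should give the cis epoxide syn to O6. C7=C8 is expected to react before C4=C5, which is deactivated by two allylic C–O bonds and shielded by the silyloxy-bearing C3 lying cis to C6; C1=C10 is out of reach of the directing group.

Step 13
Reactants: 21 (3S,6R,7R,8S)-3-[(tert-butyldimethylsilyl)oxy]-7,8-epoxy-4,10-dimethylcyclodeca-1(10)E,4Z-dien-6-ol; 22 (diethoxyphosphoryl)acetic acid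
Product: 23 (3S,6R,7S,8S)-3-[(tert-butyldimethylsilyl)oxy]-7,8-epoxy-4,10-dimethylcyclodeca-1(10)E,4Z-dien-6-yl (diethoxyphosphoryl)acetate (target numbering)
Conditions: DCC, DMAP (10 mol %), CH2Cl2, 0 °C → rt
Reagents that add atoms: none
Why: Steglich esterification; the activated phosphonoacetic acid acylates the hindered secondary alcohol under neutral conditions that leave the epoxide intact (the descriptor at C7 changes only through the priority rules).

Step 14
Reactants: 23 (3S,6R,7S,8S)-3-[(tert-butyldimethylsilyl)oxy]-7,8-epoxy-4,10-dimethylcyclodeca-1(10)E,4Z-dien-6-yl (diethoxyphosphoryl)acetate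
Product: 25 (3S,6R,7R,8S)-3-[(tert-butyldimethylsilyl)oxy]-8-hydroxygermacra-1(10)E,4Z,11(13)-trien-12,6-olide, via phosphono lactone carbanion 24 (not isolated)
Conditions: NaH (1.1 equiv), THF, 0 → 45 °C; then paraformaldehyde, 0 °C → rt
Reagents that add atoms: formaldehyde (from paraformaldehyde), C=O
Why: NaH removes the only acidic C–H, and the carbanion C11 attacks C7 from the face opposite to the epoxide oxygen, forming C7–C11 and the lactone by a 5-exo-tet closure while the oxirane C8–O bond is kept as an alkoxide; the closest known reaction type is the intramolecular opening of an epoxide by a tethered stabilised ester carbanion, followed by Horner–Wadsworth–Emmons methylenation of the α-phosphono lactone. Proton transfer from C11 to the C8 alkoxide gives the phosphonate carbanion 24, so one equivalent of base serves both stages, and 24 condenses with formaldehyde to form C11=C13 with loss of diethyl phosphate. C7 is set by SN2 inversion: the epoxide oxygen and O6 are on the same face, so C11 enters on the other face and the lactone is trans-fused (6R,7R); C8 keeps the configuration of the epoxide (8S, the epimer of the target, corrected in step 18). Attack at C7 and not C8 is secured by ring size (five-membered exo against six-membered endo closure) and by the short tether, which cannot reach C8 collinearly with its C–O bond. The backside trajectory needs the C6–O and C7–O(epoxide) bonds roughly antiperiplanar, a conformer the ten-membered ring can reach with a C5–C6–C7–C8 torsion near 120–140°. Side reactions are limited by the acylated O6 (no Payne rearrangement), the silylated O3, and the small excess of base, which should not leave a C8 alkoxide free to attack the lactone or phosphorus.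

Step 15
Reactants: 26 angelic acid
Product: 27 (2Z)-2-methylbut-2-en-1-ol
Conditions: LiAlH4, Et2O, 0 °C
Reagents that add atoms: none
Why: Hydride reduction of the carboxylic acid to the primary allylic alcohol; the trisubstituted Z olefin is not reduced or isomerised at 0 °C.

Step 16
Reactants: 27 (2Z)-2-methylbut-2-en-1-ol
Product: 28 [(2R,3S)-2,3-dimethyloxiran-2-yl]methanol
Conditions: Ti(OiPr)4 (10 mol %), D-(−)-diisopropyl tartrate (12 mol %), t-BuOOH, 4 Å molecular sieves, CH2Cl2, −20 °C
Reagents that add atoms: tert-butyl hydroperoxide, CC(C)(C)OO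
Why: Sharpless asymmetric epoxidation of a primary Z allylic alcohol; D-(−)-tartrate should give the (2R,3S) epoxy alcohol, the mirror image of the sense known for 2-methyl-(Z)-alk-2-en-1-ols with the L-(+) ester.

Step 17
Reactants: 28 [(2R,3S)-2,3-dimethyloxiran-2-yl]methanol
Product: 29 (2S,3S)-2,3-dimethyloxirane-2-carboxylic acid
Conditions: RuCl3·xH2O (2 mol %), NaIO4 (3 equiv), CCl4/MeCN/H2O, rt
Reagents that add atoms: water, O
Why: Ruthenium tetroxide oxidation (Sharpless conditions) takes the primary alcohol to the acid through the aldehyde hydrate without opening the oxirane; the descriptor at C2 becomes S only through the change in priorities.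

Step 18
Reactants: 25 (3S,6R,7R,8S)-3-[(tert-butyldimethylsilyl)oxy]-8-hydroxygermacra-1(10)E,4Z,11(13)-trien-12,6-olide; 29 (2S,3S)-2,3-dimethyloxirane-2-carboxylic acid
Product: 30 (3S,6R,7R,8R)-3-[(tert-butyldimethylsilyl)oxy]-8-{[(2S,3S)-2,3-dimethyloxiran-2-yl]carbonyloxy}germacra-1(10)E,4Z,11(13)-trien-12,6-olide
Conditions: PPh3, diisopropyl azodicarboxylate, toluene, 0 °C → rt
Reagents that add atoms: none
Why: Mitsunobu esterification: the C8 hydroxyl is activated as its oxyphosphonium ion and displaced by the carboxylate of 29 with inversion, which turns the 8S alcohol into the 8R ester of the target. The glycidic acid (pKa about 3.5) is acidic enough to protonate the betaine.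

Step 19
Reactants: 30 (3S,6R,7R,8R)-3-[(tert-butyldimethylsilyl)oxy]-8-{[(2S,3S)-2,3-dimethyloxiran-2-yl]carbonyloxy}germacra-1(10)E,4Z,11(13)-trien-12,6-olide
Product: 31 (1R,3S,6R,7R,8R,10R)-3-[(tert-butyldimethylsilyl)oxy]-8-{[(2S,3S)-2,3-dimethyloxiran-2-yl]carbonyloxy}-1,10-epoxygermacra-4Z,11(13)-dien-12,6-olide
Conditions: mCPBA, NaHCO3, CH2Cl2, 0 °C
Reagents that add atoms: 3-chloroperoxybenzoic acid, OOC(=O)c1cccc(Cl)c1
Why: Electrophilic (Prilezhaev) epoxidation of the most electron-rich olefin: C1=C10 is trisubstituted and unfunctionalised, C4=C5 is flanked by two allylic oxygens and C11=C13 is conjugated to the lactone. In the lactone-locked ring the E olefin stands across the mean ring plane, so the peracid should reach only its outer face and give the (1R,10R) epoxide; the bicarbonate guards against acid-induced transannular reactions.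

Step 20
Reactants: 31 (1R,3S,6R,7R,8R,10R)-3-[(tert-butyldimethylsilyl)oxy]-8-{[(2S,3S)-2,3-dimethyloxiran-2-yl]carbonyloxy}-1,10-epoxygermacra-4Z,11(13)-dien-12,6-olide
Product: 32 (1R,3S,6R,7R,8R,10R)-8-{[(2S,3S)-2,3-dimethyloxiran-2-yl]carbonyloxy}-1,10-epoxy-3-hydroxygermacra-4Z,11(13)-dien-12,6-olide (CNP0268255.2)
Conditions: HF·pyridine, pyridine, THF, 0 °C → rt
Reagents that add atoms: none
Why: Fluoride cleavage of the secondary allylic silyl ether; the pyridine buffer should keep the medium from opening the 1,10-epoxide or the glycidic ester, and no base strong enough to add to the methylene lactone is present.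

## Compound list

1 | pent-1-en-4-yne | C#CCC=C | starting material
2 | oxirane | C1CO1 | starting material
3 | dimethyl[(1E)-2-methylpenta-1,4-dien-1-yl]alane | C=CC/C(C)=C/[Al](C)C | intermediate
4 | lithium butyl(dimethyl)[(1E)-2-methylpenta-1,4-dien-1-yl]alanate | [Li+].C=CC/C(C)=C/[Al-](C)(C)CCCC | intermediate
5 | (3E)-4-methylhepta-3,6-dien-1-ol | OCC/C=C(\C)CC=C | intermediate
6 | (3E)-4-methylhepta-3,6-dienal | O=CC/C=C(\C)CC=C | intermediate
7 | ethynyltrimethylsilane | C#C[Si](C)(C)C | starting material
8 | (3S,5E)-6-methyl-1-(trimethylsilyl)nona-5,8-dien-1-yn-3-ol | C[Si](C)(C)C#C[C@@H](O)C/C=C(\C)CC=C | intermediate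
9 | (3S,5E)-6-methylnona-5,8-dien-1-yn-3-ol | C#C[C@@H](O)C/C=C(\C)CC=C | intermediate
10 | bromomagnesium alkoxide of the (Z)-alkenylmagnesium bromide from 9 | Br[Mg]/C=C(/C)[C@@H](O[Mg]Br)C/C=C(\C)CC=C | intermediate
11 | (1Z,3S,5E)-1-iodo-2,6-dimethylnona-1,5,8-trien-3-ol | I/C=C(/C)[C@@H](O)C/C=C(\C)CC=C | intermediate
12 | tert-butyl{[(1Z,3S,5E)-1-iodo-2,6-dimethylnona-1,5,8-trien-3-yl]oxy}dimethylsilane | I/C=C(/C)[C@@H](O[Si](C)(C)C(C)(C)C)C/C=C(\C)CC=C | intermediate
13 | N-methoxy-N-methylprop-2-enamide | C=CC(=O)N(C)OC | starting material
14 | (Z)-alkenyllithium from 12 | [Li]/C=C(/C)[C@@H](O[Si](C)(C)C(C)(C)C)C/C=C(\C)CC=C | intermediate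
15 | lithium hemiaminal (tetrahedral adduct of 14 and 13) | [Li]OC(C=C)(N(C)OC)/C=C(/C)[C@@H](O[Si](C)(C)C(C)(C)C)C/C=C(\C)CC=C | intermediate
16 | (4Z,6S,8E)-6-[(tert-butyldimethylsilyl)oxy]-5,9-dimethyldodeca-1,4,8,11-tetraen-3-one | C=CC(=O)/C=C(/C)[C@@H](O[Si](C)(C)C(C)(C)C)C/C=C(\C)CC=C | intermediate
17 | (3S,4Z,6S,8E)-6-[(tert-butyldimethylsilyl)oxy]-5,9-dimethyldodeca-1,4,8,11-tetraen-3-ol | C=C[C@H](O)/C=C(/C)[C@@H](O[Si](C)(C)C(C)(C)C)C/C=C(\C)CC=C | intermediate
18 | (3S,4Z,6S,8E)-6-[(tert-butyldimethylsilyl)oxy]-5,9-dimethyl-3-[(triethylsilyl)oxy]dodeca-1,4,8,11-tetraene | C=C[C@H](O[Si](CC)(CC)CC)/C=C(/C)[C@@H](O[Si](C)(C)C(C)(C)C)C/C=C(\C)CC=C | intermediate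
19 | (3S,6S)-3-[(tert-butyldimethylsilyl)oxy]-4,10-dimethyl-6-[(triethylsilyl)oxy]cyclodeca-1(10)E,4Z,7Z-triene (target numbering) | CC[Si](CC)(CC)O[C@@H]1/C=C(/C)[C@@H](O[Si](C)(C)C(C)(C)C)C/C=C(\C)C/C=C\1 | intermediate
20 | (3S,6S)-3-[(tert-butyldimethylsilyl)oxy]-4,10-dimethylcyclodeca-1(10)E,4Z,7Z-trien-6-ol (target numbering) | O[C@@H]1/C=C(/C)[C@@H](O[Si](C)(C)C(C)(C)C)C/C=C(\C)C/C=C\1 | intermediate
21 | (3S,6R,7R,8S)-3-[(tert-butyldimethylsilyl)oxy]-7,8-epoxy-4,10-dimethylcyclodeca-1(10)E,4Z-dien-6-ol (target numbering; epoxide oxygen cis to the hydroxyl) | O[C@@H]1/C=C(/C)[C@@H](O[Si](C)(C)C(C)(C)C)C/C=C(\C)C[C@@H]2O[C@H]12 | intermediate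
22 | (diethoxyphosphoryl)acetic acid | CCOP(=O)(OCC)CC(=O)O | starting material
23 | (3S,6R,7S,8S)-3-[(tert-butyldimethylsilyl)oxy]-7,8-epoxy-4,10-dimethylcyclodeca-1(10)E,4Z-dien-6-yl (diethoxyphosphoryl)acetate (target numbering) | CCOP(=O)(OCC)CC(=O)O[C@@H]1/C=C(/C)[C@@H](O[Si](C)(C)C(C)(C)C)C/C=C(\C)C[C@@H]2O[C@H]12 | intermediate
24 | sodium salt of the C11 carbanion of the 11-(diethoxyphosphoryl) analogue of lactone 25 | [Na+].CCOP(=O)(OCC)[C-]1C(=O)O[C@@H]2/C=C(/C)[C@@H](O[Si](C)(C)C(C)(C)C)C/C=C(\C)C[C@H](O)[C@@H]12 | intermediate
25 | (3S,6R,7R,8S)-3-[(tert-butyldimethylsilyl)oxy]-8-hydroxygermacra-1(10)E,4Z,11(13)-trien-12,6-olide | C=C1C(=O)O[C@@H]2/C=C(/C)[C@@H](O[Si](C)(C)C(C)(C)C)C/C=C(\C)C[C@H](O)[C@@H]12 | intermediate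
26 | angelic acid, (2Z)-2-methylbut-2-enoic acid | C/C=C(/C)C(=O)O | starting material
27 | (2Z)-2-methylbut-2-en-1-ol | C/C=C(/C)CO | intermediate
28 | [(2R,3S)-2,3-dimethyloxiran-2-yl]methanol | OC[C@@]1(C)O[C@H]1C | intermediate
29 | (2S,3S)-2,3-dimethyloxirane-2-carboxylic acid | OC(=O)[C@@]1(C)O[C@H]1C | intermediate
30 | (3S,6R,7R,8R)-3-[(tert-butyldimethylsilyl)oxy]-8-{[(2S,3S)-2,3-dimethyloxiran-2-yl]carbonyloxy}germacra-1(10)E,4Z,11(13)-trien-12,6-olide | C=C1C(=O)O[C@@H]2/C=C(/C)[C@@H](O[Si](C)(C)C(C)(C)C)C/C=C(\C)C[C@@H](OC(=O)[C@@]3(C)O[C@H]3C)[C@@H]12 | intermediate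
31 | (1R,3S,6R,7R,8R,10R)-3-[(tert-butyldimethylsilyl)oxy]-8-{[(2S,3S)-2,3-dimethyloxiran-2-yl]carbonyloxy}-1,10-epoxygermacra-4Z,11(13)-dien-12,6-olide | C=C1C(=O)O[C@@H]2/C=C(/C)[C@@H](O[Si](C)(C)C(C)(C)C)C[C@H]3O[C@]3(C)C[C@@H](OC(=O)[C@@]3(C)O[C@H]3C)[C@@H]12 | intermediate
32 | (1R,3S,6R,7R,8R,10R)-8-{[(2S,3S)-2,3-dimethyloxiran-2-yl]carbonyloxy}-1,10-epoxy-3-hydroxygermacra-4Z,11(13)-dien-12,6-olide (CNP0268255.2) | C=C1C(=O)O[C@@H]2/C=C(/C)[C@@H](O)C[C@H]3O[C@]3(C)C[C@@H](OC(=O)[C@@]3(C)O[C@H]3C)[C@@H]12 | target

## Step count and least certain steps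

Total: 20 steps. Longest linear sequence: 17 steps (steps 1–14 and 18–20); acid 29 is made in 3 steps (15–17) and joins in step 18.

**Step 14 (key step).** The stabilised carbanion is a weak nucleophile and C7 is inductively deactivated by the neighbouring acyloxy carbon, so the opening may be slow. Loss of the phosphonoacetyl group by acyl transfer, base-induced isomerisation of the epoxide to an allylic alcohol, or attack at C8 could then compete. After closure, the C8 alkoxide may draw the lactone over to O8 or attack phosphorus.
Fallback (sets out from 21, returns at 25): 21 is acetylated (Ac2O, DMAP, pyridine) to the C6 acetate F1. Its lithium enolate (LiN(SiMe3)2, THF, −78 → 0 °C), a much stronger carbon nucleophile, should close the ring by the same 5-exo opening at C7 and give the α-unsubstituted hydroxy lactone F2. The methylene group is then added in the classical way: aminomethylation of the lactone enolate (LiN(iPr)2, 2.2 equiv, then dimethylmethyleneiminium iodide) gives the Mannich base F3, and N-methylation (MeI) and elimination (NaHCO3) lead to 25.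

**Step 10.** Ring strain may make closure slower than intermolecular metathesis, which leads to oligomers. If a carbene nevertheless forms at C7, it can close a seven-membered ring onto C1=C10 and cut the chain. The new olefin may also form trans, which would change the later stereochemical course.
Fallback (sets out from 16, returns at 20): the metathesis is run on dienone 16 with the same catalyst. A vinyl ketone does not carry the ruthenium alkylidene, so the only productive carbene sits at C8, and the sp2 carbon at C6 eases transannular strain; this should give the ring dienone F4. Reduction of F4 (NaBH4, CeCl3·7H2O, MeOH, −78 °C, or (R)-2-methyl-CBS-oxazaborolidine with catecholborane) then sets C6 on the ring and gives 20; the epimers are separable and the unwanted one is re-oxidised with MnO2. Should metathesis fail in every form, the fallback under step 12 closes the ring at a different bond.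

**Step 12.** O6 is allylic to both C7=C8 and C4=C5, so oxygen delivery to the trisubstituted C4=C5 bond may compete. In a ten-membered ring the face selectivity of the directed epoxidation may also be lower than in eight- and nine-membered rings.
Fallback (sets out from 12, returns at 21): the terminal alkene of 12 is extended by Z-selective cross-metathesis with cis-but-2-ene-1,4-diol, using the cyclometalated ruthenium catalyst Ru(NO3)(=CH-C6H4-2-OiPr)(C,C-chelating N-adamantyl-N′-(2,6-diisopropylphenyl)imidazolinylidene), to the Z allylic alcohol F5. As the only allylic alcohol in the molecule it is epoxidised by Ti(OiPr)4, D-(−)-diethyl tartrate and t-BuOOH to the cis epoxy alcohol F6, with the site fixed by structure and the face by the reagent. Dess–Martin oxidation gives the epoxy aldehyde F7. An intramolecular Nozaki–Hiyama–Kishi addition (CrCl2, NiCl2 1 mol %, DMSO/THF, high dilution) then closes the ring at C5–C6, and Felkin–Anh addition anti to the epoxide C–O bond should give the syn carbinol 21.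

**Step 8.** Both flanks of the ketone are alkenyl groups, so the catalyst may discriminate poorly between the faces. The C3 stereocentre may also be mismatched with the catalyst.
Fallback (sets out from 16, returns at 17): 16 is reduced without control (NaBH4, CeCl3·7H2O, MeOH, −78 °C) to the mixture of C6 epimers F8. The mixture is resolved by Sharpless kinetic resolution (Ti(OiPr)4, L-(+)-diisopropyl tartrate, t-BuOOH 0.6 equiv, CH2Cl2, −20 °C). The 6R epimer should be epoxidised at its vinyl group to the erythro epoxy alcohol F9, which is separated, while the 6S epimer 17 is recovered; its Z trisubstituted olefin belongs to the slowest substrate class for this catalyst.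

**Step 18.** The C8 hydroxyl is hindered, next to the ring fusion. The activated alcohol may eliminate towards C9 or C7 instead of being displaced, or the reaction may stall at the oxyphosphonium stage.
Fallback (sets out from 25, returns at 30): 25 is converted (ClCH2SO2Cl, pyridine, 0 °C) into the chloromethanesulfonate F10. This is displaced with inversion by the caesium salt of 29 (Cs2CO3, 18-crown-6, toluene, 60 °C), a separate activation that avoids the basic betaine.

**Step 19.** Facial selectivity depends on the ring conformer; if the methyl group C14 can flip to the other side, the diastereomeric epoxide forms. Acid from the reagent may also trigger transannular cyclisation.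
Fallback (sets out from 30, returns at 31): Shi epoxidation with the D-fructose-derived ketone, Oxone (2KHSO5·KHSO4·K2SO4) and K2CO3 in MeCN/dimethoxymethane/H2O at 0 °C. This puts the face under reagent control, and the spiro transition state predicts the (1R,10R) epoxide for this E trisubstituted olefin. No new compound is involved.

## Further compounds

F1 | step 14 | C6 acetate of epoxy alcohol 21 | CC(=O)O[C@@H]1/C=C(/C)[C@@H](O[Si](C)(C)C(C)(C)C)C/C=C(\C)C[C@@H]2O[C@H]12
F2 | step 14 | (3S,6R,7R,8S)-3-[(tert-butyldimethylsilyl)oxy]-8-hydroxy-13-norgermacra-1(10)E,4Z-dien-12,6-olide | C1C(=O)O[C@@H]2/C=C(/C)[C@@H](O[Si](C)(C)C(C)(C)C)C/C=C(\C)C[C@H](O)[C@@H]12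
F3 | step 14 | 11-[(dimethylamino)methyl] derivative of F2 (C11 epimers) | CN(C)CC1C(=O)O[C@@H]2/C=C(/C)[C@@H](O[Si](C)(C)C(C)(C)C)C/C=C(\C)C[C@H](O)[C@@H]12
F4 | step 10 | (3S)-3-[(tert-butyldimethylsilyl)oxy]-4,10-dimethylcyclodeca-1(10)E,4Z,7Z-trien-6-one (target numbering) | O=C1/C=C(/C)[C@@H](O[Si](C)(C)C(C)(C)C)C/C=C(\C)C/C=C\1
F5 | step 12 | (2Z,5E,8S,9Z)-8-[(tert-butyldimethylsilyl)oxy]-10-iodo-5,9-dimethyldeca-2,5,9-trien-1-ol | I/C=C(/C)[C@@H](O[Si](C)(C)C(C)(C)C)C/C=C(\C)C/C=C\CO
F6 | step 12 | cis epoxy alcohol from F5, [(2R,3S)-3-substituted oxiran-2-yl]methanol | I/C=C(/C)[C@@H](O[Si](C)(C)C(C)(C)C)C/C=C(\C)C[C@@H]1O[C@@H]1CO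
F7 | step 12 | cis epoxy aldehyde from F6 | I/C=C(/C)[C@@H](O[Si](C)(C)C(C)(C)C)C/C=C(\C)C[C@@H]1O[C@@H]1C=O
F8 | step 8 | (4Z,6S,8E)-6-[(tert-butyldimethylsilyl)oxy]-5,9-dimethyldodeca-1,4,8,11-tetraen-3-ol as the mixture of C3 epimers | C=CC(O)/C=C(/C)[C@@H](O[Si](C)(C)C(C)(C)C)C/C=C(\C)CC=C
F9 | step 8 | erythro 1,2-epoxide of the 3R epimer of 17 | C1O[C@H]1[C@@H](O)/C=C(/C)[C@@H](O[Si](C)(C)C(C)(C)C)C/C=C(\C)CC=C
F10 | step 18 | C8 chloromethanesulfonate of 25 | C=C1C(=O)O[C@@H]2/C=C(/C)[C@@H](O[Si](C)(C)C(C)(C)C)C/C=C(\C)C[C@H](OS(=O)(=O)CCl)[C@@H]12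
F0 | step 19 | none | none
A1 | alternative 1 | trans-fused 13-nor lactone of the (1(10)E,4Z)-cyclodecadien-3-one with a 4-methoxybenzyl ether at C8 | O=C1O[C@@H]2/C=C(/C)C(=O)C/C=C(\C)C[C@@H](OCc3ccc(OC)cc3)[C@H]2C1
A2 | alternative 2 | (1(10)E,4Z)-cyclodecadien-6-one with a benzyldimethylsilyl group at C8 and a tert-butyldimethylsilyl ether at C3 | C1[C@H]([Si](C)(C)Cc2ccccc2)C/C(C)=C/C[C@H](O[Si](C)(C)C(C)(C)C)/C(C)=C\C1=O
A3 | alternative 3 | trans-fused 13-nor lactone of the (1(10)E,4Z)-cyclodecadiene with a tert-butyldimethylsilyl ether at C3 and a 4-methoxybenzyl ether at C8 | O=C1O[C@@H]2/C=C(/C)[C@@H](O[Si](C)(C)C(C)(C)C)C/C=C(\C)C[C@@H](OCc3ccc(OC)cc3)[C@H]2C1
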